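**Plan**
- Retrosynthesis: the two sulfate S–O bonds (O3, O7) and the protecting groups go first. The flavonol is then cut at C2–C1' and C3–O, giving 5,7-bis(benzyloxy)chromone and an arylmagnesium bromide. The chromone is cut at O1–C2 and C2–C3, giving phloroacetophenone and a one-carbon unit.
- Enabling feature: in ring C, C2 and C3 are the β- and α-carbons of the C4 enone and carry ring B and an oxygen. This is the pattern left by conjugate arylation followed by oxidation of the enol derivative.
- Forward: ring A is bought and ring C is closed by enaminone cyclisation (O1–C2). Ring B goes onto C2 and oxygen onto C3 in one telescoped operation, followed by dehydrogenation, debenzylation, bis-sulfation and desilylation.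
- Regiocontrol of sulfation: O5 and O7 carry benzyl and O3' carries triisopropylsilyl (TIPS). Hydrogenolysis frees O7 and the chelated O5 while O3' stays masked until both sulfates are in place.
- Stereochemistry: the target is achiral. The trans C2/C3 stereocentres of the intermediate come from anti epoxidation and are erased by the dehydrogenation.

Key step: step 5

Remark on the chemistry: the aryl sulfate monoesters 16 and 17 are drawn as free hydrogen sulfates, as in the target. In the flask they would be ammonium salts, and 17 is released as the acid only in the final cold cation exchange.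

**Step 1**
Reactants: 1 2,4,6-trihydroxyacetophenone
Product: 2 1-[2,4-bis(benzyloxy)-6-hydroxyphenyl]ethan-1-one
Conditions: BnBr (2.1 equiv), K2CO3, DMF, rt
Reagents that add atoms: benzyl bromide, BrCc1ccccc1
Why: Williamson etherification, in which the 4-OH and one ortho OH are alkylated while the remaining ortho hydroxyl, hydrogen-bonded to the acetyl carbonyl, is too weakly nucleophilic to react with a limited amount of benzyl bromide.

**Step 2**
Reactants: 2 1-[2,4-bis(benzyloxy)-6-hydroxyphenyl]ethan-1-one; 3 N,N-dimethylformamide dimethyl acetal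
Product: 5 5,7-bis(benzyloxy)-4H-chromen-4-one, via enaminone 4 (not isolated)
Conditions: 3, toluene, 100 °C; concentrate; conc. HCl, CH2Cl2, 40 °C
Reagents that add atoms: N,N-dimethylformamide dimethyl acetal (3), COC(OC)N(C)C (supplies C2 of the chromone)
Why: Enaminone chromone synthesis, in which the acetal condenses with the acetyl methyl group to the β-dimethylamino enone and acid then drives 6-endo attack of the phenol on the β-carbon with loss of dimethylamine, closing ring C without harming the benzyl ethers.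

**Step 3**
Reactants: 6 5-bromo-2-methoxyphenol
Product: 7 (5-bromo-2-methoxyphenoxy)tri(propan-2-yl)silane
Conditions: TIPSCl, imidazole, DMF, rt
Reagents that add atoms: chlorotri(propan-2-yl)silane, CC(C)[Si](Cl)(C(C)C)C(C)C
Why: Imidazole-mediated O-silylation of a phenol, with the bulky TIPS group chosen because it should survive Grignard formation, peracid, buffered hot acetic acid and hydrogenolysis yet fall to fluoride at the end.

**Step 4**
Reactants: 7 (5-bromo-2-methoxyphenoxy)tri(propan-2-yl)silane
Product: 8 {4-methoxy-3-[tri(propan-2-yl)silyloxy]phenyl}magnesium bromide (titrated THF solution)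
Conditions: Mg turnings (I2 crystal), THF, 50 °C
Reagents that add atoms: magnesium, [Mg]
Why: Grignard formation by insertion of magnesium into the aryl C–Br bond, for which the methyl and silyl ethers are inert spectators.

**Step 5**
Reactants: 5 5,7-bis(benzyloxy)-4H-chromen-4-one; 8 {4-methoxy-3-[tri(propan-2-yl)silyloxy]phenyl}magnesium bromide
Product: 13 rac-(2R,3R)-5,7-bis(benzyloxy)-3-hydroxy-2-{4-methoxy-3-[tri(propan-2-yl)silyloxy]phenyl}-2,3-dihydro-4H-chromen-4-one, via benzopyrylium triflate 9 (not isolated), via silyl enol ether 10 (not isolated), via siloxy epoxide 11 (not isolated), via 3-silyloxy ketone 12 (not isolated)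
Conditions: TBSOTf (1.1 equiv), CH2Cl2, rt; CuBr·SMe2 (10 mol %, monovalent copper), 8 (1.3 equiv), THF, −78 to −20 °C; cold aq. NaHCO3 wash, crude solution carried on; mCPBA, NaHCO3, CH2Cl2, 0 °C; 2 M aq. HCl, THF, rt
Reagents that add atoms: tert-butyldimethylsilyl trifluoromethanesulfonate, CC(C)(C)[Si](C)(C)OS(=O)(=O)C(F)(F)F (silyl group carried by 9–12 only); 3-chloroperoxybenzoic acid, OOC(=O)c1cccc(Cl)c1 (oxygen on C3)
Why: Silylation of the C4 carbonyl oxygen turns the weakly electrophilic dialkoxychromone into the aromatic 4-siloxybenzopyrylium cation 9, to which the arylcopper species generated from 8 transfers its aryl group at C2 to give the 4-siloxy-2H-chromene 10; the peracid then epoxidises the electron-rich C3=C4 enol ether bond (11), the siloxy epoxide opens with silicon passing to O3 (12), and aqueous acid removes the alkyl silyl group. The closest known reaction types are the silyl triflate-promoted addition of organometallic reagents to chromones and the Rubottom oxidation of silyl enol ethers, here run back to back. No ring is closed; two bonds, C2–C1' and C3–O, are formed. C2 is created without control (racemate), and C3 is set relative to it because the peracid should approach the face of 10 opposite the C2 aryl group, giving the trans product. The selectivity required is attack at C2 and not at C4, which is secured because C4 of the cation bears the siloxy donor and is shielded by the peri 5-benzyloxy group while C2 is unsubstituted. In the acid work-up the alkyl O3–Si bond should cleave far faster than the aryl O3'–Si bond, so the TIPS ether and the benzyl ethers are expected to persist.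

**Step 6**
Reactants: 13 rac-(2R,3R)-5,7-bis(benzyloxy)-3-hydroxy-2-{4-methoxy-3-[tri(propan-2-yl)silyloxy]phenyl}-2,3-dihydro-4H-chromen-4-one
Product: 14 5,7-bis(benzyloxy)-3-hydroxy-2-{4-methoxy-3-[tri(propan-2-yl)silyloxy]phenyl}-4H-chromen-4-one
Conditions: I2, KOAc, AcOH, 90 °C
Reagents that add atoms: none
Why: Iodine/acetate dehydrogenation of a dihydroflavonol, in which iodination of the enol at C3 and loss of HI give the 3,4-dione that tautomerises through its C2–H to the aromatic 3-hydroxy-4-pyranone, removing both stereocentres.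

**Step 7**
Reactants: 14 5,7-bis(benzyloxy)-3-hydroxy-2-{4-methoxy-3-[tri(propan-2-yl)silyloxy]phenyl}-4H-chromen-4-one
Product: 15 3,5,7-trihydroxy-2-{4-methoxy-3-[tri(propan-2-yl)silyloxy]phenyl}-4H-chromen-4-one
Conditions: H2 (1 atm), 10% Pd/C, EtOAc/THF, rt
Reagents that add atoms: none
Why: Catalytic hydrogenolysis cleaves the two aryl benzyl ethers, while the tetrasubstituted pyranone double bond, the aryl methyl ether and the silyl ether should be untouched under one atmosphere of hydrogen in an aprotic solvent.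

**Step 8**
Reactants: 15 3,5,7-trihydroxy-2-{4-methoxy-3-[tri(propan-2-yl)silyloxy]phenyl}-4H-chromen-4-one
Product: 16 5-hydroxy-2-{4-methoxy-3-[tri(propan-2-yl)silyloxy]phenyl}-4-oxo-4H-chromene-3,7-diyl bis(hydrogen sulfate)
Conditions: SO3·NMe3 (6 equiv), Et3N, DMF, 50 °C
Reagents that add atoms: sulfur trioxide–trimethylamine complex, C[N+](C)(C)S(=O)(=O)[O-]
Why: O-Sulfation with an amine–sulfur trioxide complex, in which the 7-OH and the enolic 3-OH react while the 5-OH is held in a hydrogen bond to the C4 carbonyl and O3' is blocked by silicon, so the pattern is fixed by protection and not by relative rates.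

**Step 9**
Reactants: 16 5-hydroxy-2-{4-methoxy-3-[tri(propan-2-yl)silyloxy]phenyl}-4-oxo-4H-chromene-3,7-diyl bis(hydrogen sulfate)
Product: 17 5-hydroxy-2-(3-hydroxy-4-methoxyphenyl)-4-oxo-4H-chromene-3,7-diyl bis(hydrogen sulfate)
Conditions: Bu4NF/AcOH (1:1), THF, 0 °C to rt; sulfonic acid cation-exchange resin (H+ form), H2O/MeOH, 0 °C; lyophilise
Reagents that add atoms: none
Why: Fluoride-mediated cleavage of the aryl silyl ether, to which sulfate monoester anions are inert, followed by a brief cold pass over an acidic resin that replaces the ammonium counter-ions by protons.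

**Compound list**
1 | 2,4,6-trihydroxyacetophenone | CC(=O)c1c(O)cc(O)cc1O | starting material
2 | 1-[2,4-bis(benzyloxy)-6-hydroxyphenyl]ethan-1-one | CC(=O)c1c(O)cc(OCc2ccccc2)cc1OCc1ccccc1 | intermediate
3 | N,N-dimethylformamide dimethyl acetal | COC(OC)N(C)C | starting material
4 | (E)-1-[2,4-bis(benzyloxy)-6-hydroxyphenyl]-3-(dimethylamino)prop-2-en-1-one (not isolated) | CN(C)/C=C/C(=O)c1c(O)cc(OCc2ccccc2)cc1OCc1ccccc1 | intermediate
5 | 5,7-bis(benzyloxy)-4H-chromen-4-one | O=c1ccoc2cc(OCc3ccccc3)cc(OCc3ccccc3)c12 | intermediate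
6 | 5-bromo-2-methoxyphenol | COc1ccc(Br)cc1O | starting material
7 | (5-bromo-2-methoxyphenoxy)tri(propan-2-yl)silane | COc1ccc(Br)cc1O[Si](C(C)C)(C(C)C)C(C)C | intermediate
8 | {4-methoxy-3-[tri(propan-2-yl)silyloxy]phenyl}magnesium bromide | COc1ccc([Mg]Br)cc1O[Si](C(C)C)(C(C)C)C(C)C | intermediate
9 | 5,7-bis(benzyloxy)-4-[tert-butyl(dimethyl)silyloxy]chromenylium trifluoromethanesulfonate (not isolated) | CC(C)(C)[Si](C)(C)Oc1cc[o+]c2cc(OCc3ccccc3)cc(OCc3ccccc3)c12.[O-]S(=O)(=O)C(F)(F)F | intermediate
10 | racemic 5,7-bis(benzyloxy)-4-[tert-butyl(dimethyl)silyloxy]-2-{4-methoxy-3-[tri(propan-2-yl)silyloxy]phenyl}-2H-chromene, one enantiomer drawn (not isolated) | CC(C)(C)[Si](C)(C)OC1=C[C@@H](c2ccc(OC)c(O[Si](C(C)C)(C(C)C)C(C)C)c2)Oc2cc(OCc3ccccc3)cc(OCc3ccccc3)c21 | intermediate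
11 | racemic 3,4-epoxide of 10 (flavonoid numbering; C4 keeps the silyloxy group, oxirane oxygen on the face opposite the C2 aryl group), one enantiomer drawn (not isolated) | CC(C)(C)[Si](C)(C)O[C@@]12O[C@@H]1[C@@H](c1ccc(OC)c(O[Si](C(C)C)(C(C)C)C(C)C)c1)Oc1cc(OCc3ccccc3)cc(OCc3ccccc3)c12 | intermediate
12 | rac-(2R,3R)-5,7-bis(benzyloxy)-3-[tert-butyl(dimethyl)silyloxy]-2-{4-methoxy-3-[tri(propan-2-yl)silyloxy]phenyl}-2,3-dihydro-4H-chromen-4-one, trans (not isolated) | O=C1c2c(OCc3ccccc3)cc(OCc3ccccc3)cc2O[C@H](c2ccc(OC)c(O[Si](C(C)C)(C(C)C)C(C)C)c2)[C@H]1O[Si](C)(C)C(C)(C)C | intermediate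
13 | rac-(2R,3R)-5,7-bis(benzyloxy)-3-hydroxy-2-{4-methoxy-3-[tri(propan-2-yl)silyloxy]phenyl}-2,3-dihydro-4H-chromen-4-one, trans, one enantiomer drawn | O=C1c2c(OCc3ccccc3)cc(OCc3ccccc3)cc2O[C@H](c2ccc(OC)c(O[Si](C(C)C)(C(C)C)C(C)C)c2)[C@H]1O | intermediate
14 | 5,7-bis(benzyloxy)-3-hydroxy-2-{4-methoxy-3-[tri(propan-2-yl)silyloxy]phenyl}-4H-chromen-4-one | O=c1c(O)c(-c2ccc(OC)c(O[Si](C(C)C)(C(C)C)C(C)C)c2)oc2cc(OCc3ccccc3)cc(OCc3ccccc3)c12 | intermediate
15 | 3,5,7-trihydroxy-2-{4-methoxy-3-[tri(propan-2-yl)silyloxy]phenyl}-4H-chromen-4-one | O=c1c(O)c(-c2ccc(OC)c(O[Si](C(C)C)(C(C)C)C(C)C)c2)oc2cc(O)cc(O)c12 | intermediate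
16 | 5-hydroxy-2-{4-methoxy-3-[tri(propan-2-yl)silyloxy]phenyl}-4-oxo-4H-chromene-3,7-diyl bis(hydrogen sulfate) | COc1ccc(-c2oc3cc(OS(=O)(=O)O)cc(O)c3c(=O)c2OS(=O)(=O)O)cc1O[Si](C(C)C)(C(C)C)C(C)C | intermediate
17 | 5-hydroxy-2-(3-hydroxy-4-methoxyphenyl)-4-oxo-4H-chromene-3,7-diyl bis(hydrogen sulfate) | COc1ccc(-c2oc3cc(OS(=O)(=O)O)cc(O)c3c(=O)c2OS(=O)(=O)O)cc1O | target

**Step count**
Total: 9 steps. Longest linear sequence: 7 steps (1 → 2 → 5 → 13 → 14 → 15 → 16 → 17; the branch from 6 is equally long).

**Steps most likely to fail**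

Step 5. Aryl transfer to the donor-rich cation may stall, or the enol ether may lose silicon before the peracid acts, which would leave the C3 position unoxidised. In that case the two bonds would be made in separate, individually known operations, setting out from 5 and 8. Grignard reagent 8 is quenched with B(OMe)3 and hydrolysed to {4-methoxy-3-[tri(propan-2-yl)silyloxy]phenyl}boronic acid F1. F1 is added to chromone 5 under Pd(OCOCF3)2/2,2'-bipyridine catalysis (divalent palladium; aqueous 1,2-dichloroethane, 60 °C) to give rac-5,7-bis(benzyloxy)-2-{4-methoxy-3-[tri(propan-2-yl)silyloxy]phenyl}-2,3-dihydro-4H-chromen-4-one F2. Soft enolisation of F2 with TBSOTf/Et3N in CH2Cl2 at 0 °C then gives silyl enol ether 10, where the route is rejoined; the peracid and acid treatment of step 5 lead on to 13.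

Step 8. Sulfation of the hindered, weakly nucleophilic O3 may remain incomplete and leave hard-to-separate mixtures of mono- and disulfates. The two sulfates would then be introduced one at a time, setting out from 14, where O3 is the only free hydroxyl. Forcing sulfation (SO3·NMe3, Et3N, DMF, 60 °C) gives 5,7-bis(benzyloxy)-2-{4-methoxy-3-[tri(propan-2-yl)silyloxy]phenyl}-4-oxo-4H-chromen-3-yl hydrogen sulfate F3, which is still lipophilic enough for normal chromatography as its ammonium salt. Hydrogenolysis (H2, Pd/C, THF/MeOH with a little Et3N) gives 5,7-dihydroxy-2-{4-methoxy-3-[tri(propan-2-yl)silyloxy]phenyl}-4-oxo-4H-chromen-3-yl hydrogen sulfate F4. A slight excess of SO3·NMe3 with Et3N at rt then sulfates only the non-chelated O7 and returns the route at 16.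

Step 6. Enol iodination may be slow for the electron-rich aryl ketone, and prolonged heating risks partial loss of the silyl ether or ring contraction of the hydroxy ketone. The alternative, setting out from 13, oxidises the carbinol instead of the enol. Dess–Martin periodinane (NaHCO3, CH2Cl2, rt) should give rac-5,7-bis(benzyloxy)-2-{4-methoxy-3-[tri(propan-2-yl)silyloxy]phenyl}-2H-chromene-3,4-dione F5, which enolises on contact with Et3N or silica and returns the route at 14.

**Further compounds**
F1 | step 5 | {4-methoxy-3-[tri(propan-2-yl)silyloxy]phenyl}boronic acid | COc1ccc(B(O)O)cc1O[Si](C(C)C)(C(C)C)C(C)C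
F2 | step 5 | rac-5,7-bis(benzyloxy)-2-{4-methoxy-3-[tri(propan-2-yl)silyloxy]phenyl}-2,3-dihydro-4H-chromen-4-one | O=C1C[C@@H](c2ccc(OC)c(O[Si](C(C)C)(C(C)C)C(C)C)c2)Oc2cc(OCc3ccccc3)cc(OCc3ccccc3)c21
F3 | step 8 | 5,7-bis(benzyloxy)-2-{4-methoxy-3-[tri(propan-2-yl)silyloxy]phenyl}-4-oxo-4H-chromen-3-yl hydrogen sulfate | COc1ccc(-c2oc3cc(OCc4ccccc4)cc(OCc4ccccc4)c3c(=O)c2OS(=O)(=O)O)cc1O[Si](C(C)C)(C(C)C)C(C)C
F4 | step 8 | 5,7-dihydroxy-2-{4-methoxy-3-[tri(propan-2-yl)silyloxy]phenyl}-4-oxo-4H-chromen-3-yl hydrogen sulfate | COc1ccc(-c2oc3cc(O)cc(O)c3c(=O)c2OS(=O)(=O)O)cc1O[Si](C(C)C)(C(C)C)C(C)C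
F5 | step 6 | rac-5,7-bis(benzyloxy)-2-{4-methoxy-3-[tri(propan-2-yl)silyloxy]phenyl}-2H-chromene-3,4-dione | O=C1C(=O)[C@@H](c2ccc(OC)c(O[Si](C(C)C)(C(C)C)C(C)C)c2)Oc2cc(OCc3ccccc3)cc(OCc3ccccc3)c21
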